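**Plan**

1. The target is (2S)-naringenin with a (2R)-1-methylpiperidin-2-yl group on C6. The retrosynthesis opens ring C at C4–C4a (Friedel–Crafts acylation) and O1–C2 (Mitsunobu etherification), removes the N-methyl group, and cuts the piperidine at N1'–C6' and C2'–C3'.
2. Enabling feature: C2' is a benzylic amine carbon on C6 of ring A, which lies between the oxygen-bearing C5 and C7 and para to C8a–O1. Ring A plus C2' is therefore a symmetric 2,4,6-trioxygenated benzaldehyde, and C3'–C6' is a four-carbon unit that is nucleophilic at C3' and electrophilic at C6'.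
3. Forward order: aldehyde → N-sulfinyl aldimine → piperidine (first ring) → N-methylation and release of the para phenol → ether to the ring B fragment (O1–C2) → carboxylic acid → ring C by acylation at either of the two equivalent positions ortho to O1 → global hydrogenolysis.
4. Stereochemistry: C2' (R) comes from the (S)-tert-butanesulfinyl auxiliary in the Grignard addition. C2 (S) comes from a phosphoric acid-catalysed allylboration that gives the R carbinol, which the Mitsunobu step inverts.

Key step: step 5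

Remark: flavanone locants (O1, C2–C8a, ring B on C2) are used for the chromanone and primed locants for the piperidine; CIP analysis of the given structure gives the 2S,2'R isomer.

**Step 1**
Reactants: 1 2,4,6-trihydroxybenzaldehyde
Product: 2 2,6-dihydroxy-4-[(triisopropylsilyl)oxy]benzaldehyde
Conditions: i-Pr3SiCl (1.05 equiv), imidazole, DMF, 0 °C
Reagents that add atoms: triisopropylsilyl chloride, CC(C)[Si](Cl)(C(C)C)C(C)C
Why: Chemoselective O-silylation: the 4-hydroxyl is the most acidic and the only one not hydrogen-bonded to the formyl oxygen, so one equivalent of the bulky silyl chloride should react there and leave the two chelated hydroxyls free.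

**Step 2**
Reactants: 2 2,6-dihydroxy-4-[(triisopropylsilyl)oxy]benzaldehyde
Product: 3 2,6-bis(benzyloxy)-4-[(triisopropylsilyl)oxy]benzaldehyde
Conditions: BnBr (2.5 equiv), K2CO3, n-Bu4NI (cat.), dry acetone, reflux
Reagents that add atoms: benzyl bromide, BrCc1ccccc1
Why: Williamson ether synthesis on the two remaining chelated phenols; the hindered triisopropylsilyl aryl ether is expected to survive anhydrous K2CO3 in acetone.

**Step 3**
Reactants: 3 2,6-bis(benzyloxy)-4-[(triisopropylsilyl)oxy]benzaldehyde; 4 (S)-2-methylpropane-2-sulfinamide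
Product: 5 (S,E)-N-{2,6-bis(benzyloxy)-4-[(triisopropylsilyl)oxy]benzylidene}-2-methylpropane-2-sulfinamide
Conditions: Ti(OEt)4 (2 equiv), THF, 65 °C
Reagents that add atoms: none
Why: Ti(OEt)4-mediated condensation of an aldehyde with tert-butanesulfinamide (Ellman imine formation), in which the Lewis acid activates the electron-rich, doubly ortho-substituted formyl group and binds the water, should give the E aldimine only.

**Step 4**
Reactants: 6 1-bromo-4-chlorobutane
Product: 7 4-chlorobutylmagnesium bromide (ether solution, titrated and used directly)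
Conditions: Mg turnings, I2 (cat.), Et2O, 0 °C to rt
Reagents that add atoms: magnesium, [Mg]
Why: Grignard formation by magnesium insertion into the weaker C–Br bond, the primary C–Cl bond being inert at this temperature; ether is used instead of THF so that no strongly coordinating solvent enters step 5.

**Step 5**
Reactants: 5 (S,E)-N-{2,6-bis(benzyloxy)-4-[(triisopropylsilyl)oxy]benzylidene}-2-methylpropane-2-sulfinamide; 7 4-chlorobutylmagnesium bromide
Product: 9 (2R)-2-{2,6-bis(benzyloxy)-4-[(triisopropylsilyl)oxy]phenyl}-1-[(S)-tert-butylsulfinyl]piperidine, via acyclic chloro sulfinamide 8 (not isolated)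
Conditions: 7 (2 equiv), toluene, −78 to −20 °C; then KN(SiMe3)2 (3 equiv, in THF), −20 °C to rt
Reagents that add atoms: none
Why: 7 adds to the C=N bond of the N-sulfinyl aldimine (Ellman-type 1,2-addition, forming C2'–C3'), and the halomagnesium sulfinamide 8, turned into its more nucleophilic potassium salt by KN(SiMe3)2, then displaces the terminal chloride (N1'–C6'). The closest known reaction type is the addition of ω-haloalkyl Grignard reagents to N-tert-butanesulfinyl imines followed by base-induced N-alkylation to 2-substituted pyrrolidines and piperidines. The piperidine ring closes in the 6-exo-tet mode by SN2 attack of nitrogen on a primary carbon. C2' is controlled by the sulfur stereocentre: in toluene magnesium is bound to the sulfinyl oxygen and the alkyl group is delivered through a six-membered chair with the tert-butyl group equatorial, which for the (S)-configured E aldimine leads to the R configuration. Facial selectivity is the only selectivity the step needs, since the symmetric arene offers no regiochemical choice and the aldimine has no α-hydrogen; it is secured by the auxiliary together with the non-coordinating solvent, which should keep the sulfinyl-bound chair ahead of a transition state chelated by an ortho benzyloxy oxygen. The configuration of 9 is to be verified (for example by crystallography of the hydrochloride of 10) before material is carried forward.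

**Step 6**
Reactants: 9 (2R)-2-{2,6-bis(benzyloxy)-4-[(triisopropylsilyl)oxy]phenyl}-1-[(S)-tert-butylsulfinyl]piperidine
Product: 10 (2R)-2-{2,6-bis(benzyloxy)-4-[(triisopropylsilyl)oxy]phenyl}piperidine
Conditions: HCl (4 M in dioxane, 3 equiv), MeOH, 0 °C, 30 min; then aq. NaOH
Reagents that add atoms: none
Why: Acid cleavage of the N–S bond of a tert-butanesulfinamide (standard auxiliary removal with methanolic HCl), kept short and cold so that the aryl silyl ether and the electron-rich benzylic C–N bond are left alone.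

**Step 7**
Reactants: 10 (2R)-2-{2,6-bis(benzyloxy)-4-[(triisopropylsilyl)oxy]phenyl}piperidine
Product: 11 (2R)-2-{2,6-bis(benzyloxy)-4-[(triisopropylsilyl)oxy]phenyl}-1-methylpiperidine
Conditions: aq. CH2O (37%), NaBH(OAc)3, ClCH2CH2Cl, rt
Reagents that add atoms: formaldehyde, C=O
Why: Reductive amination (N-methylation through the N-methyleneiminium ion and NaBH(OAc)3); both ring positions ortho to C2' carry benzyloxy groups, so a Pictet–Spengler-type closure cannot compete, and C2' is not touched.

**Step 8**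
Reactants: 11 (2R)-2-{2,6-bis(benzyloxy)-4-[(triisopropylsilyl)oxy]phenyl}-1-methylpiperidine
Product: 12 3,5-bis(benzyloxy)-4-[(2R)-1-methylpiperidin-2-yl]phenol
Conditions: n-Bu4NF, AcOH (1 equiv), THF, 0 °C
Reagents that add atoms: none
Why: Fluoride-mediated cleavage of the aryl silyl ether, buffered with acetic acid, frees only the oxygen para to the piperidine, the future O1.

**Step 9**
Reactants: 13 4-hydroxybenzaldehyde
Product: 14 benzyl 4-formylphenyl carbonate
Conditions: ClCO2Bn, Et3N, CH2Cl2, 0 °C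
Reagents that add atoms: benzyl chloroformate, O=C(Cl)OCc1ccccc1
Why: O-Acylation of the phenol with a chloroformate; the aryl carbonate takes electron density out of ring B, which should hold the later substitution at the benzylic carbon on the SN2 path and protect the C2–O bond in acid, and it leaves by hydrogenolysis together with the benzyl ethers.

**Step 10**
Reactants: 14 benzyl 4-formylphenyl carbonate; 15 2-allyl-4,4,5,5-tetramethyl-1,3,2-dioxaborolane
Product: 17 benzyl 4-[(1R)-1-hydroxybut-3-en-1-yl]phenyl carbonate, via pinacol borate ester 16 (not isolated)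
Conditions: 15 (1.2 equiv), (R)-3,3'-bis(2,4,6-triisopropylphenyl)-1,1'-binaphthyl-2,2'-diyl hydrogen phosphate (5 mol%), toluene, −30 °C; aqueous work-up
Reagents that add atoms: none
Why: Chiral phosphoric acid-catalysed allylboration of an aryl aldehyde through a closed six-membered chair in which the acid is hydrogen-bonded to a boronate oxygen; the (R)-acid is expected to deliver the allyl group to the Re face and so set the R carbinol centre, whose configuration is to be confirmed (Mosher esters) before the coupling.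

**Step 11**
Reactants: 12 3,5-bis(benzyloxy)-4-[(2R)-1-methylpiperidin-2-yl]phenol; 17 benzyl 4-[(1R)-1-hydroxybut-3-en-1-yl]phenyl carbonate
Product: 18 benzyl 4-[(1S)-1-{3,5-bis(benzyloxy)-4-[(2R)-1-methylpiperidin-2-yl]phenoxy}but-3-en-1-yl]phenyl carbonate
Conditions: PPh3, i-PrO2CN=NCO2i-Pr (added last), toluene, 0 °C to rt
Reagents that add atoms: none
Why: Mitsunobu etherification: the phenoxide of 12 displaces the oxyphosphonium derivative of the secondary benzylic alcohol in an SN2 reaction with inversion, which turns the R carbinol into the S configuration of C2 and forms O1–C2.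

**Step 12**
Reactants: 18 benzyl 4-[(1S)-1-{3,5-bis(benzyloxy)-4-[(2R)-1-methylpiperidin-2-yl]phenoxy}but-3-en-1-yl]phenyl carbonate
Product: 20 benzyl 4-[(1S)-1-{3,5-bis(benzyloxy)-4-[(2R)-1-methylpiperidin-2-yl]phenoxy}-3-oxopropyl]phenyl carbonate, via vicinal diol 19 (not isolated)
Conditions: OsO4 (2 mol%), NaIO4 (4 equiv), 2,6-lutidine, dioxane–H2O (3:1), rt; crude product used at once
Reagents that add atoms: osmium tetroxide, O=[Os](=O)(=O)=O (oxygen carrier); sodium periodate, [Na+].[O-]I(=O)(=O)=O (terminal oxidant)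
Why: Lemieux–Johnson oxidation (osmium-catalysed dihydroxylation followed by periodate glycol cleavage) of the terminal alkene is selective in the presence of the arenes, the carbonate and the tertiary amine; the aldehyde is taken on at once because a β-aryloxy aldehyde can eliminate.

**Step 13**
Reactants: 20 benzyl 4-[(1S)-1-{3,5-bis(benzyloxy)-4-[(2R)-1-methylpiperidin-2-yl]phenoxy}-3-oxopropyl]phenyl carbonate
Product: 21 (3S)-3-{3,5-bis(benzyloxy)-4-[(2R)-1-methylpiperidin-2-yl]phenoxy}-3-(4-{[(benzyloxy)carbonyl]oxy}phenyl)propanoic acid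
Conditions: NaClO2, NaH2PO4, 2-methyl-2-butene (excess), t-BuOH–H2O, 0 °C to rt
Reagents that add atoms: sodium chlorite, [Na+].[O-]Cl=O
Why: Pinnick oxidation of the aldehyde to the acid; the buffered, weakly acidic medium keeps the amine protonated so that β-elimination of the aryloxy group is not triggered, and the alkene scavenger removes HOCl before it can chlorinate ring A.

**Step 14**
Reactants: 21 (3S)-3-{3,5-bis(benzyloxy)-4-[(2R)-1-methylpiperidin-2-yl]phenoxy}-3-(4-{[(benzyloxy)carbonyl]oxy}phenyl)propanoic acid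
Product: 23 benzyl 4-{(2S)-5,7-bis(benzyloxy)-6-[(2R)-1-methylpiperidin-2-yl]-4-oxo-3,4-dihydro-2H-chromen-2-yl}phenyl carbonate, via acyl trifluoroacetate 22 (not isolated)
Conditions: CF3CO2H (1.1 equiv), then (CF3CO)2O (2 equiv), CH2Cl2, 0 °C to rt; aq. NaHCO3
Reagents that add atoms: none
Why: Intramolecular Friedel–Crafts acylation through the mixed trifluoroacetic anhydride onto the trialkoxy-substituted ring A (C4–C4a, closing the six-membered ring C); the two positions ortho to O1 are equivalent, so only the 6-substituted chromanone can form, the amine is masked as its trifluoroacetate salt, and no Lewis acid is needed.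

**Step 15**
Reactants: 23 benzyl 4-{(2S)-5,7-bis(benzyloxy)-6-[(2R)-1-methylpiperidin-2-yl]-4-oxo-3,4-dihydro-2H-chromen-2-yl}phenyl carbonate
Product: 24 (2S)-5,7-dihydroxy-2-(4-hydroxyphenyl)-6-[(2R)-1-methylpiperidin-2-yl]-2,3-dihydro-4H-chromen-4-one
Conditions: H2 (1 atm), 10% Pd/C, EtOAc–MeOH, rt
Reagents that add atoms: none
Why: Catalytic hydrogenolysis of the two benzyl ethers and of the benzyl carbonate (which then loses CO2) under neutral conditions at room temperature, stopped at the uptake of three equivalents, so that the C4 ketone, the C2–O1 bond and the C2'–N bond are not reduced and neither stereocentre is exposed to base or acid.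

**Compound list**

1 | 2,4,6-trihydroxybenzaldehyde | O=Cc1c(O)cc(O)cc1O | starting material
2 | 2,6-dihydroxy-4-[(triisopropylsilyl)oxy]benzaldehyde | O=Cc1c(O)cc(O[Si](C(C)C)(C(C)C)C(C)C)cc1O | intermediate
3 | 2,6-bis(benzyloxy)-4-[(triisopropylsilyl)oxy]benzaldehyde | O=Cc1c(OCc2ccccc2)cc(O[Si](C(C)C)(C(C)C)C(C)C)cc1OCc1ccccc1 | intermediate
4 | (S)-2-methylpropane-2-sulfinamide ((S)-tert-butanesulfinamide) | CC(C)(C)[S@](=O)N | starting material
5 | (S,E)-N-{2,6-bis(benzyloxy)-4-[(triisopropylsilyl)oxy]benzylidene}-2-methylpropane-2-sulfinamide | CC(C)(C)[S@](=O)/N=C/c1c(OCc2ccccc2)cc(O[Si](C(C)C)(C(C)C)C(C)C)cc1OCc1ccccc1 | intermediate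
6 | 1-bromo-4-chlorobutane | ClCCCCBr | starting material
7 | 4-chlorobutylmagnesium bromide | ClCCCC[Mg]Br | intermediate
8 | (S)-N-[(1R)-1-{2,6-bis(benzyloxy)-4-[(triisopropylsilyl)oxy]phenyl}-5-chloropentyl]-2-methylpropane-2-sulfinamide (present as its N-magnesium, then N-potassium salt) | CC(C)(C)[S@](=O)N[C@H](CCCCCl)c1c(OCc2ccccc2)cc(O[Si](C(C)C)(C(C)C)C(C)C)cc1OCc1ccccc1 | intermediate (not isolated)
9 | (2R)-2-{2,6-bis(benzyloxy)-4-[(triisopropylsilyl)oxy]phenyl}-1-[(S)-tert-butylsulfinyl]piperidine | CC(C)(C)[S@](=O)N1CCCC[C@@H]1c1c(OCc2ccccc2)cc(O[Si](C(C)C)(C(C)C)C(C)C)cc1OCc1ccccc1 | intermediate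
10 | (2R)-2-{2,6-bis(benzyloxy)-4-[(triisopropylsilyl)oxy]phenyl}piperidine | N1CCCC[C@@H]1c1c(OCc2ccccc2)cc(O[Si](C(C)C)(C(C)C)C(C)C)cc1OCc1ccccc1 | intermediate
11 | (2R)-2-{2,6-bis(benzyloxy)-4-[(triisopropylsilyl)oxy]phenyl}-1-methylpiperidine | CN1CCCC[C@@H]1c1c(OCc2ccccc2)cc(O[Si](C(C)C)(C(C)C)C(C)C)cc1OCc1ccccc1 | intermediate
12 | 3,5-bis(benzyloxy)-4-[(2R)-1-methylpiperidin-2-yl]phenol | CN1CCCC[C@@H]1c1c(OCc2ccccc2)cc(O)cc1OCc1ccccc1 | intermediate
13 | 4-hydroxybenzaldehyde | O=Cc1ccc(O)cc1 | starting material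
14 | benzyl 4-formylphenyl carbonate | O=Cc1ccc(OC(=O)OCc2ccccc2)cc1 | intermediate
15 | 2-allyl-4,4,5,5-tetramethyl-1,3,2-dioxaborolane (allylboronic acid pinacol ester) | C=CCB1OC(C)(C)C(C)(C)O1 | starting material
16 | benzyl 4-{(1R)-1-[(4,4,5,5-tetramethyl-1,3,2-dioxaborolan-2-yl)oxy]but-3-en-1-yl}phenyl carbonate | C=CC[C@@H](OB1OC(C)(C)C(C)(C)O1)c1ccc(OC(=O)OCc2ccccc2)cc1 | intermediate (not isolated)
17 | benzyl 4-[(1R)-1-hydroxybut-3-en-1-yl]phenyl carbonate | C=CC[C@@H](O)c1ccc(OC(=O)OCc2ccccc2)cc1 | intermediate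
18 | benzyl 4-[(1S)-1-{3,5-bis(benzyloxy)-4-[(2R)-1-methylpiperidin-2-yl]phenoxy}but-3-en-1-yl]phenyl carbonate | CN1CCCC[C@@H]1c1c(OCc2ccccc2)cc(O[C@@H](CC=C)c2ccc(OC(=O)OCc3ccccc3)cc2)cc1OCc1ccccc1 | intermediate
19 | benzyl 4-[(1S)-1-{3,5-bis(benzyloxy)-4-[(2R)-1-methylpiperidin-2-yl]phenoxy}-3,4-dihydroxybutyl]phenyl carbonate (both epimers at the secondary carbinol) | CN1CCCC[C@@H]1c1c(OCc2ccccc2)cc(O[C@@H](CC(O)CO)c2ccc(OC(=O)OCc3ccccc3)cc2)cc1OCc1ccccc1 | intermediate (not isolated)
20 | benzyl 4-[(1S)-1-{3,5-bis(benzyloxy)-4-[(2R)-1-methylpiperidin-2-yl]phenoxy}-3-oxopropyl]phenyl carbonate | CN1CCCC[C@@H]1c1c(OCc2ccccc2)cc(O[C@@H](CC=O)c2ccc(OC(=O)OCc3ccccc3)cc2)cc1OCc1ccccc1 | intermediate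
21 | (3S)-3-{3,5-bis(benzyloxy)-4-[(2R)-1-methylpiperidin-2-yl]phenoxy}-3-(4-{[(benzyloxy)carbonyl]oxy}phenyl)propanoic acid | CN1CCCC[C@@H]1c1c(OCc2ccccc2)cc(O[C@@H](CC(=O)O)c2ccc(OC(=O)OCc3ccccc3)cc2)cc1OCc1ccccc1 | intermediate
22 | (3S)-3-{3,5-bis(benzyloxy)-4-[(2R)-1-methylpiperidin-2-yl]phenoxy}-3-(4-{[(benzyloxy)carbonyl]oxy}phenyl)propanoic trifluoroacetic anhydride | CN1CCCC[C@@H]1c1c(OCc2ccccc2)cc(O[C@@H](CC(=O)OC(=O)C(F)(F)F)c2ccc(OC(=O)OCc3ccccc3)cc2)cc1OCc1ccccc1 | intermediate (not isolated)
23 | benzyl 4-{(2S)-5,7-bis(benzyloxy)-6-[(2R)-1-methylpiperidin-2-yl]-4-oxo-3,4-dihydro-2H-chromen-2-yl}phenyl carbonate | CN1CCCC[C@@H]1c1c(OCc2ccccc2)cc2c(c1OCc1ccccc1)C(=O)C[C@@H](c1ccc(OC(=O)OCc3ccccc3)cc1)O2 | intermediate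
24 | (2S)-5,7-dihydroxy-2-(4-hydroxyphenyl)-6-[(2R)-1-methylpiperidin-2-yl]-2,3-dihydro-4H-chromen-4-one | CN1CCCC[C@@H]1c1c(O)cc2c(c1O)C(=O)C[C@@H](c1ccc(O)cc1)O2 | target

**Step count**

Total: 15 steps. Longest linear sequence: 12 steps (1, 2, 3, 5, 6, 7, 8, 11, 12, 13, 14, 15). Step 4 and steps 9–10 are side branches.

**Steps most likely to fail**

Step 5. What may go wrong: an ortho benzyloxy oxygen binds magnesium and opens a second, arene-chelated transition state, so that facial selectivity drops or inverts; the ring closure may also lag behind the addition. The fallback sets out from 5 and returns at 9. The aldimine 5 is allylated with allyl bromide and indium powder in THF at 60 °C, which also runs through a sulfinyl-bound chair but tolerates donor groups and coordinating media, to give the homoallylic sulfinamide F1. N-Allylation (KN(SiMe3)2, allyl bromide, DMF) gives the N-allyl diene F2. Ring-closing metathesis with the second-generation Grubbs catalyst RuCl2(=CHPh)(PCy3)(H2IMes) in CH2Cl2 closes the 1,2,3,6-tetrahydropyridine F3. Diimide (2-nitrobenzenesulfonyl hydrazide, Et3N) then saturates C4'=C5' without touching the benzyl ethers and gives 9.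

Step 11. What may go wrong: the benzylic oxyphosphonium ion ionises before the phenoxide attacks (erosion of configuration at C2), eliminates to the 1-aryl-1,3-diene, or the phenoxide takes up the benzyloxycarbonyl group instead. The fallback sets out from 12 and returns at 24; it builds ring C in the classical order, carbon first. Friedel–Crafts acetylation of 12 ortho to the hydroxyl (Ac2O, BF3·OEt2; both ortho positions are equivalent and the para position is occupied) gives the 2-hydroxyacetophenone F4. Claisen–Schmidt condensation with 4-(benzyloxy)benzaldehyde (KOH, EtOH) gives the 2'-hydroxychalcone F5. Oxa-Michael cyclisation through its single free hydroxyl (NaOAc, EtOH, reflux) gives the 6-substituted flavanone as two C2 epimers, which are diastereomers because of C2' and are separated by chromatography into the 2S tribenzyl flavanone F6 and the 2R tribenzyl flavanone F7; F7 is returned to the chalcone equilibrium with base. Hydrogenolysis of F6 (H2, 10% Pd/C) gives 24. This route gives up reagent control at C2 in exchange for long-known chemistry.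

Step 14. What may go wrong: acid-promoted heterolysis of the benzylic C2–O1 bond before acylation (loss of the phenol or of configuration at C2), or ring opening at the electron-rich benzylic C2'–N bond with epimerisation. The fallback sets out from 18 and returns at 23; it makes the C4–C4a bond under neutral conditions by a Nozaki–Hiyama–Kishi reaction. Iodination of 18 at one of the two equivalent positions ortho to the ether oxygen (N-iodosuccinimide, CF3CO2H, MeCN, 0 °C) gives the aryl iodide F8. Lemieux–Johnson cleavage as in step 12 gives the iodo aldehyde F9. CrCl2 with catalytic NiCl2 in DMF closes ring C to the chroman-4-ol F10 (both C4 epimers), and Dess–Martin periodinane oxidises it to 23.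

**Further compounds**

F1 | step 5 | (S)-N-[(1R)-1-{2,6-bis(benzyloxy)-4-[(triisopropylsilyl)oxy]phenyl}but-3-en-1-yl]-2-methylpropane-2-sulfinamide | CC(C)(C)[S@](=O)N[C@H](CC=C)c1c(OCc2ccccc2)cc(O[Si](C(C)C)(C(C)C)C(C)C)cc1OCc1ccccc1
F2 | step 5 | (S)-N-allyl-N-[(1R)-1-{2,6-bis(benzyloxy)-4-[(triisopropylsilyl)oxy]phenyl}but-3-en-1-yl]-2-methylpropane-2-sulfinamide | CC(C)(C)[S@](=O)N(CC=C)[C@H](CC=C)c1c(OCc2ccccc2)cc(O[Si](C(C)C)(C(C)C)C(C)C)cc1OCc1ccccc1
F3 | step 5 | (2R)-2-{2,6-bis(benzyloxy)-4-[(triisopropylsilyl)oxy]phenyl}-1-[(S)-tert-butylsulfinyl]-1,2,3,6-tetrahydropyridine | CC(C)(C)[S@](=O)N1CC=CC[C@@H]1c1c(OCc2ccccc2)cc(O[Si](C(C)C)(C(C)C)C(C)C)cc1OCc1ccccc1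
F4 | step 11 | 1-{2,4-bis(benzyloxy)-6-hydroxy-3-[(2R)-1-methylpiperidin-2-yl]phenyl}ethan-1-one | CN1CCCC[C@@H]1c1c(OCc2ccccc2)cc(O)c(C(C)=O)c1OCc1ccccc1
F5 | step 11 | (E)-1-{2,4-bis(benzyloxy)-6-hydroxy-3-[(2R)-1-methylpiperidin-2-yl]phenyl}-3-[4-(benzyloxy)phenyl]prop-2-en-1-one | CN1CCCC[C@@H]1c1c(OCc2ccccc2)cc(O)c(C(=O)/C=C/c2ccc(OCc3ccccc3)cc2)c1OCc1ccccc1
F6 | step 11 | (2S)-5,7-bis(benzyloxy)-2-[4-(benzyloxy)phenyl]-6-[(2R)-1-methylpiperidin-2-yl]-2,3-dihydro-4H-chromen-4-one | CN1CCCC[C@@H]1c1c(OCc2ccccc2)cc2c(c1OCc1ccccc1)C(=O)C[C@@H](c1ccc(OCc3ccccc3)cc1)O2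
F7 | step 11 | (2R)-5,7-bis(benzyloxy)-2-[4-(benzyloxy)phenyl]-6-[(2R)-1-methylpiperidin-2-yl]-2,3-dihydro-4H-chromen-4-one | CN1CCCC[C@@H]1c1c(OCc2ccccc2)cc2c(c1OCc1ccccc1)C(=O)C[C@H](c1ccc(OCc3ccccc3)cc1)O2
F8 | step 14 | benzyl 4-[(1S)-1-{3,5-bis(benzyloxy)-2-iodo-4-[(2R)-1-methylpiperidin-2-yl]phenoxy}but-3-en-1-yl]phenyl carbonate | CN1CCCC[C@@H]1c1c(OCc2ccccc2)c(I)c(O[C@@H](CC=C)c2ccc(OC(=O)OCc3ccccc3)cc2)cc1OCc1ccccc1
F9 | step 14 | benzyl 4-[(1S)-1-{3,5-bis(benzyloxy)-2-iodo-4-[(2R)-1-methylpiperidin-2-yl]phenoxy}-3-oxopropyl]phenyl carbonate | CN1CCCC[C@@H]1c1c(OCc2ccccc2)c(I)c(O[C@@H](CC=O)c2ccc(OC(=O)OCc3ccccc3)cc2)cc1OCc1ccccc1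
F10 | step 14 | benzyl 4-{(2S)-5,7-bis(benzyloxy)-4-hydroxy-6-[(2R)-1-methylpiperidin-2-yl]-3,4-dihydro-2H-chromen-2-yl}phenyl carbonate (both C4 epimers) | CN1CCCC[C@@H]1c1c(OCc2ccccc2)cc2c(c1OCc1ccccc1)C(O)C[C@@H](c1ccc(OC(=O)OCc3ccccc3)cc1)O2
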